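**Retrosynthetic overview**

- Target 16 comes from its triisopropylsilyl ether 15 by fluoride desilylation of the 3'-oxygen.
- 15 is cut at the C2–C1' bond into 5,6,7,8-tetramethoxychromone 9 and arylboronic acid 14. The strategy rests on C2 being the β-carbon of the C2=C3–C4=O enone of ring C, which is where an aryl group on palladium is delivered.
- 9 comes from 2-hydroxyacetophenone 7 by enaminone closure of ring C (the only ring formed in the route). 7 comes from phenol 5 by Fries rearrangement, and 5 from 1,2,3,4-tetramethoxybenzene 1 by formylation and Baeyer–Villiger oxidation.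
- 14 comes from 2,3-dimethoxyphenol 10 by silylation, iridium-catalysed C–H borylation and pinacol cleavage. C1' of ring B is the only ring C–H with a hydrogen on both neighbouring carbons, so steric control places boron there.
- Rings A and B are bought as benzene rings; ring C is closed in step 4; the key step closes no ring.

Key step: step 8

Remark: the target has no stereocentre; the only geometric element in the route is the E double bond of the transient enaminone 8.

**Route**

Step 1
Reactants: 1 1,2,3,4-tetramethoxybenzene
Product: 3 2,3,4,5-tetramethoxybenzaldehyde, via aryl iminium dichlorophosphate 2 (not isolated)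
Conditions: POCl3, DMF, 0 → 80 °C; then H2O, 60 °C
Reagents that add atoms: N,N-dimethylformamide, CN(C)C=O; water, O
Why: Vilsmeier–Haack formylation, in which the two equivalent ring C–H positions of 1 (each ortho and para to methoxy groups) can give only one aldehyde once the iminium salt is hydrolysed.

Step 2
Reactants: 3 2,3,4,5-tetramethoxybenzaldehyde
Product: 5 2,3,4,5-tetramethoxyphenol, via 2,3,4,5-tetramethoxyphenyl formate 4 (not isolated)
Conditions: mCPBA, CH2Cl2, 0 °C → rt; aq. Na2S2O3/NaHCO3 wash; then K2CO3 (cat.), MeOH, rt, argon
Reagents that add atoms: 3-chloroperbenzoic acid, OOC(=O)c1cccc(Cl)c1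
Why: Baeyer–Villiger (Dakin-type) oxidation in which the electron-rich aryl group migrates to give the formate, which is methanolysed only after the peracid has been destroyed so that the oxidation-prone phenol never meets the oxidant.

Step 3
Reactants: 5 2,3,4,5-tetramethoxyphenol
Product: 7 1-(2-hydroxy-3,4,5,6-tetramethoxyphenyl)ethan-1-one, via 2,3,4,5-tetramethoxyphenyl acetate 6 (not isolated)
Conditions: Ac2O (1.2 equiv), BF3·OEt2 (3 equiv), AcOH, 25 → 70 °C; then H2O
Reagents that add atoms: acetic anhydride, CC(=O)OC(C)=O
Why: O-acetylation followed by BF3-promoted Fries rearrangement, in which the acetyl group can only go to the single free ring carbon, which lies ortho to the phenol oxygen, and the chelated ortho-hydroxy ketone is the thermodynamic sink.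

Step 4
Reactants: 7 1-(2-hydroxy-3,4,5,6-tetramethoxyphenyl)ethan-1-one
Product: 9 5,6,7,8-tetramethoxy-4H-chromen-4-one, via E-enaminone 8 (not isolated)
Conditions: Me2NCH(OMe)2, toluene, 100 °C; evaporate; then conc. HCl, CH2Cl2, 40 °C
Reagents that add atoms: N,N-dimethylformamide dimethyl acetal, COC(OC)N(C)C
Why: Enaminone condensation of the methyl ketone followed by acid-promoted intramolecular oxa-Michael addition of the phenol and elimination of dimethylamine, which closes pyranone ring C with C2 and C3 unsubstituted.

Step 5
Reactants: 10 2,3-dimethoxyphenol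
Product: 11 (2,3-dimethoxyphenoxy)tri(propan-2-yl)silane
Conditions: iPr3SiCl, imidazole, DMF, rt
Reagents that add atoms: chlorotri(propan-2-yl)silane, CC(C)[Si](Cl)(C(C)C)C(C)C
Why: Imidazole-mediated O-silylation of a phenol, giving a bulky silyl ether that tolerates the borylation and the oxidative coupling and adds steric shielding at the neighbouring ring C–H.

Step 6
Reactants: 11 (2,3-dimethoxyphenoxy)tri(propan-2-yl)silane; 12 bis(pinacolato)diboron
Product: 13 2-[3,4-dimethoxy-5-(triisopropylsilyloxy)phenyl]-4,4,5,5-tetramethyl-1,3,2-dioxaborolane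
Conditions: [Ir(OMe)(cod)]2 (1.5 mol %), 4,4'-di-tert-butyl-2,2'-bipyridine (3 mol %), B2pin2 (1.0 equiv), THF, 80 °C
Reagents that add atoms: bis(pinacolato)diboron, CC1(C)OB(OC1(C)C)B1OC(C)(C)C(C)(C)O1
Why: Sterically governed iridium-catalysed aromatic C–H borylation, which should select the one ring C–H of 11 that has no ortho substituent (between the C–H next to OMe and the C–H next to the silyloxy group), the carbon that becomes C1'.

Step 7
Reactants: 13 2-[3,4-dimethoxy-5-(triisopropylsilyloxy)phenyl]-4,4,5,5-tetramethyl-1,3,2-dioxaborolane
Product: 14 [3,4-dimethoxy-5-(triisopropylsilyloxy)phenyl]boronic acid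
Conditions: NaIO4, NH4OAc, acetone/H2O (1:1), rt
Reagents that add atoms: water, O
Why: Hydrolysis of the pinacol boronate driven by periodate glycol cleavage of the released pinacol, under buffered conditions that leave the aryl silyl ether untouched.

Step 8
Reactants: 9 5,6,7,8-tetramethoxy-4H-chromen-4-one; 14 [3,4-dimethoxy-5-(triisopropylsilyloxy)phenyl]boronic acid (2.5 equiv)
Product: 15 2-[3,4-dimethoxy-5-(triisopropylsilyloxy)phenyl]-5,6,7,8-tetramethoxy-4H-chromen-4-one
Conditions: Pd(OCOCF3)2 (10 mol %), 2,2'-bipyridine (12 mol %), O2 (1 atm), dry DMSO, 80 °C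
Reagents that add atoms: none
Why: The boronic acid hands its aryl group to the bipyridine-ligated divalent palladium centre, and the arylpalladium species adds syn across C2=C3 of 9, with the aryl group going to the β-carbon C2 and palladium to C3, where it is held as a C- or O-bound palladium enolate. Tautomerisation of this enolate brings palladium syn to the C2 hydrogen, β-hydride elimination re-forms the C2=C3 double bond of the flavone, and O2 returns the palladium hydride to divalent palladium. The closest known reaction type is the oxidative boron-Heck arylation of chromones and coumarins with arylboronic acids under divalent palladium and oxygen. No ring is closed and no stereocentre is made; the only new bond is C2–C1'. The step needs C2 rather than C3 selectivity, and the polarity of the enone provides it, because a nucleophilic aryl on palladium migrates to the electron-poor β-carbon, whereas C3 arylation would require electrophilic palladation of the chromone, which this boronic-acid-driven manifold does not offer. Dry DMSO disfavours protonolysis of the enolate, and the excess of 14 covers loss to protodeboronation and homocoupling.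

Step 9
Reactants: 15 2-[3,4-dimethoxy-5-(triisopropylsilyloxy)phenyl]-5,6,7,8-tetramethoxy-4H-chromen-4-one
Product: 16 3'-hydroxy-5,6,7,8,4',5'-hexamethoxyflavone
Conditions: Bu4NF, AcOH, THF, 0 °C → rt
Reagents that add atoms: none
Why: Fluoride-induced desilylation of an aryl silyl ether, buffered with acetic acid so that the phenol is released without exposing the flavone to a basic phenoxide medium.

**Compound list**

1 | 1,2,3,4-tetramethoxybenzene | COc1ccc(OC)c(OC)c1OC | starting material
2 | N,N-dimethyl-(2,3,4,5-tetramethoxybenzylidene)iminium dichlorophosphate | COc1cc(C=[N+](C)C)c(OC)c(OC)c1OC.[O-]P(=O)(Cl)Cl | intermediate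
3 | 2,3,4,5-tetramethoxybenzaldehyde | COc1cc(C=O)c(OC)c(OC)c1OC | intermediate
4 | 2,3,4,5-tetramethoxyphenyl formate | COc1cc(OC=O)c(OC)c(OC)c1OC | intermediate
5 | 2,3,4,5-tetramethoxyphenol | COc1cc(O)c(OC)c(OC)c1OC | intermediate
6 | 2,3,4,5-tetramethoxyphenyl acetate | COc1cc(OC(C)=O)c(OC)c(OC)c1OC | intermediate
7 | 1-(2-hydroxy-3,4,5,6-tetramethoxyphenyl)ethan-1-one | CC(=O)c1c(O)c(OC)c(OC)c(OC)c1OC | intermediate
8 | (E)-3-(dimethylamino)-1-(2-hydroxy-3,4,5,6-tetramethoxyphenyl)prop-2-en-1-one | CN(C)/C=C/C(=O)c1c(O)c(OC)c(OC)c(OC)c1OC | intermediate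
9 | 5,6,7,8-tetramethoxy-4H-chromen-4-one | COc1c(OC)c(OC)c2occc(=O)c2c1OC | intermediate
10 | 2,3-dimethoxyphenol | COc1cccc(O)c1OC | starting material
11 | (2,3-dimethoxyphenoxy)tri(propan-2-yl)silane | COc1cccc(O[Si](C(C)C)(C(C)C)C(C)C)c1OC | intermediate
12 | bis(pinacolato)diboron | CC1(C)OB(OC1(C)C)B1OC(C)(C)C(C)(C)O1 | starting material
13 | 2-[3,4-dimethoxy-5-(triisopropylsilyloxy)phenyl]-4,4,5,5-tetramethyl-1,3,2-dioxaborolane | COc1cc(B2OC(C)(C)C(C)(C)O2)cc(O[Si](C(C)C)(C(C)C)C(C)C)c1OC | intermediate
14 | [3,4-dimethoxy-5-(triisopropylsilyloxy)phenyl]boronic acid | OB(O)c1cc(OC)c(OC)c(O[Si](C(C)C)(C(C)C)C(C)C)c1 | intermediate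
15 | 2-[3,4-dimethoxy-5-(triisopropylsilyloxy)phenyl]-5,6,7,8-tetramethoxy-4H-chromen-4-one | COc1cc(-c2cc(=O)c3c(OC)c(OC)c(OC)c(OC)c3o2)cc(O[Si](C(C)C)(C(C)C)C(C)C)c1OC | intermediate
16 | 3'-hydroxy-5,6,7,8,4',5'-hexamethoxyflavone | COc1cc(-c2cc(=O)c3c(OC)c(OC)c(OC)c(OC)c3o2)cc(O)c1OC | target

**Step count**

Total: 9 steps. Longest linear sequence: 6 steps (steps 1, 2, 3, 4, 8, 9); the ring B branch (steps 5, 6, 7) joins at step 8.

**Steps most likely to fail**

1. Step 8. The palladium enolate may be protonated before β-hydride elimination, so that the coupling stalls at the dihydro stage, and the electron-rich boronic acid may be used up by protodeboronation or oxidative homocoupling. The fallback separates bond formation from oxidation. It sets out from 9 and 14 and comes back to the route at 15. Chromone 9 and boronic acid 14 are combined in a deliberate conjugate addition (Pd(OCOCF3)2, 2,2'-bipyridine, NH4PF6, H2O, 1,2-dichloroethane, 60 °C, no oxidant), in which protonolysis of the enolate is the intended turnover step. This should give racemic 2-[3,4-dimethoxy-5-(triisopropylsilyloxy)phenyl]-5,6,7,8-tetramethoxy-2,3-dihydro-4H-chromen-4-one F1. The flavanone is then dehydrogenated with DDQ in 1,4-dioxane at reflux to give 15.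

2. Step 3. The Lewis acid may cleave the methyl ether that flanks the new carbonyl (chelation-assisted demethylation), or the reaction may stop at the O-acetate. The fallback replaces electrophilic acylation by directed ortho-metalation. It sets out from 5 and comes back at 7. Phenol 5 is protected with MOMCl and iPr2NEt in CH2Cl2 as 1,2,3,4-tetramethoxy-5-(methoxymethoxy)benzene F2. Treatment with n-BuLi in THF at 0 °C removes the single remaining ring hydrogen, which lies between the methoxymethoxy and a methoxy group, to give [2,3,4,5-tetramethoxy-6-(methoxymethoxy)phenyl]lithium F3. This is quenched with N-methoxy-N-methylacetamide and worked up with dilute HCl to give 1-[2,3,4,5-tetramethoxy-6-(methoxymethoxy)phenyl]ethan-1-one F4. Catalytic HCl in MeOH at 50 °C removes the acetal and gives 7.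

3. Step 7. Liberation of the boronic acid may be incomplete, or the electron-rich arene may lose boron during the periodate cleavage. The fallback replaces oxidative destruction of pinacol by transesterification to a tetracoordinate aminoboronate. It sets out from 13 and comes back at 14. Boronate 13 is stirred with diethanolamine in Et2O, from which 2-[3,4-dimethoxy-5-(triisopropylsilyloxy)phenyl]-1,3,6,2-dioxazaborocane F5 should precipitate. Brief shaking of the filtered solid with 0.1 M HCl and Et2O releases 14 into the organic layer.

**Further compounds**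

F1 | step 8 | 2-[3,4-dimethoxy-5-(triisopropylsilyloxy)phenyl]-5,6,7,8-tetramethoxy-2,3-dihydro-4H-chromen-4-one (racemic) | COc1cc(C2CC(=O)c3c(OC)c(OC)c(OC)c(OC)c3O2)cc(O[Si](C(C)C)(C(C)C)C(C)C)c1OC
F2 | step 3 | 1,2,3,4-tetramethoxy-5-(methoxymethoxy)benzene | COCOc1cc(OC)c(OC)c(OC)c1OC
F3 | step 3 | [2,3,4,5-tetramethoxy-6-(methoxymethoxy)phenyl]lithium | [Li]c1c(OCOC)c(OC)c(OC)c(OC)c1OC
F4 | step 3 | 1-[2,3,4,5-tetramethoxy-6-(methoxymethoxy)phenyl]ethan-1-one | CC(=O)c1c(OCOC)c(OC)c(OC)c(OC)c1OC
F5 | step 7 | 2-[3,4-dimethoxy-5-(triisopropylsilyloxy)phenyl]-1,3,6,2-dioxazaborocane | COc1cc(B2OCCNCCO2)cc(O[Si](C(C)C)(C(C)C)C(C)C)c1OC
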